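**Assumption:** α/β follow the usual neo-clerodane drawing of the target (C17, C19, C20 α; H-10, C11 β), and the simple building blocks 1, 2, 5, 13, 16 and the chiral catalyst/ligand are purchased. The route is a paper design; nothing here has been run.

## Retrosynthetic overview

1. Endgame: the 6,19-diacetate and the 4-OH/18-Cl chlorohydrin come from a 6,19-acetonide and HCl opening of the 4α,18-epoxide; the butenolide is attached at C12–C13 by an asymmetric Nozaki–Hiyama–Kishi coupling.
2. Ring A (formed second): singlet-oxygen dearomatisation of a 2,5-disubstituted furan unmasks a cis-enedione (furan carbons = C1–C4, both oxygens in place), which closes C4–C5 by intramolecular Mukaiyama aldol, setting C4 and C5.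
3. Ring B (formed first): catalytic asymmetric Diels–Alder of tiglic aldehyde (C8, C9, C11, C17, C20) with a 2-silyloxydiene made from 5-(hydroxymethyl)furfural (C10, C1–C4, C18) and methyl acetoacetate (C5–C7, C19).
4. C10 is then inverted to the trans-decalin, and C1/C6 are set by thermodynamic (dissolving-metal) reduction.

## Route

**Step 1**
Reactants: 1, 5-(hydroxymethyl)furfural; 2, methyl acetoacetate
Product: 3, methyl (2Z)-2-acetyl-3-[5-(hydroxymethyl)furan-2-yl]prop-2-enoate
Conditions: piperidine (cat.), AcOH (cat.), CH2Cl2, 4 Å MS, 0 °C → rt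
Reagents that add atoms: none
Why: Knoevenagel condensation; the aldehyde carbon becomes C10, and the favoured Z isomer (furyl trans to acetyl) puts the furan on the "outside" of the later diene.

**Step 2**
Reactants: 3
Product: 4, methyl (2Z)-3-{5-[(triisopropylsilyloxy)methyl]furan-2-yl}-2-[1-(triisopropylsilyloxy)ethenyl]prop-2-enoate
Conditions: TIPSOTf (2.3 equiv), Et3N, CH2Cl2, −78 → 0 °C
Reagents that add atoms: triisopropylsilyl triflate, CC(C)[Si](C(C)C)(C(C)C)OS(=O)(=O)C(F)(F)F
Why: Kinetic enol silylation of the only enolisable site (acetyl CH3) gives the 2-silyloxy-1,3-diene, and the primary alcohol (C18–OH) is silylated in the same operation.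

**Step 3**
Reactants: 4; 5, (E)-2-methylbut-2-enal (tiglic aldehyde)
Product: 6, ring-B cyclohexene: C5(CO2Me)=C6(OTIPS), C8 α-Me, C9 α-Me and β-CHO, C10 β-[5-(TIPSOCH2)furan-2-yl] (H-10 α)
Conditions: (S)-o-tolyl-oxazaborolidine·HNTf2 (Corey oxazaborolidinium, 20 mol %), CH2Cl2, −78 → −40 °C
Reagents that add atoms: none
Why: Lewis-acid-catalysed Diels–Alder of a 2-silyloxydiene with an α-substituted enal (new diene substrate): the enol-ether terminus C7 bonds to the enal β-carbon C8 and C10 to C9 ("para", polarity-matched); suprafacial addition to the E-enal fixes C17/C20 cis; the endo-CHO transition state (both methyls exo) puts CHO cis to the furan; the catalyst sets the absolute configuration (use the antipode if the facial sense proves opposite).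

**Step 4**
Reactants: 6
Product: 7, as 6 but with C9 β-vinyl (C11=C12H2) in place of CHO
Conditions: Ph3PCH3Br, KHMDS, THF, −78 → 0 °C
Reagents that add atoms: methyltriphenylphosphonium bromide, C[P+](c1ccccc1)(c1ccccc1)c1ccccc1.[Br-]
Why: Wittig methylenation of the non-enolisable neopentyl aldehyde adds C12 and masks the side chain as a vinyl group inert to singlet oxygen and Li/NH3.

**Step 5 (key step, part 1: dearomatisation)**
Reactants: 7
Product: 8, Z-enedione: the furan is opened to C10–C(=O)–CH=CH–C(=O)–CH2OTIPS (C1 and C4 ketones, Z-C2=C3); ring B, the silyl enol ether ester and the vinyl group are unchanged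
Conditions: O2, hν (visible), TPP (cat.), CH2Cl2, −78 °C; then Me2S, −78 → −20 °C, dark; solution used directly without purification
Reagents that add atoms: dioxygen, O=O (one O retained; the other carbonyl oxygen is the former furan oxygen)
Why: Furan photooxygenation: [4+2] addition of 1O2 to the electron-rich 2,5-dialkylfuran is much faster than reaction at the ester-deactivated silyl enol ether or the vinyl group, and Me2S reduction of the endoperoxide gives the cis-enedione with the Z geometry needed for ring closure.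

**Step 6 (key step, part 2: ring A closure)**
Reactants: 8
Product: 9, cis-fused decalin (H-10 α): Δ2-1-ketone, 4α-OH, 4β-CH2OTIPS, 5α-CO2Me, 6-ketone, 8α-Me, 9α-Me, 9β-vinyl
Conditions: TiCl4 (3 equiv), CH2Cl2, −78 °C; aq. NaHCO3
Reagents that add atoms: none
Why: Proposed new method: TiCl4 activates the C4 ketone for a 6-exo intramolecular Mukaiyama aldol by the β-ketoester silyl enol ether (C5), which attacks from the β face (syn to C1, anti to the axial C9-methyl) to set C5, while Ti chelation between O4 and the ester carbonyl puts O4 α and CH2OTIPS on the β face to set C4; the closest known reaction type is the Lewis-acid intramolecular Mukaiyama aldol cyclisation onto ketones.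

**Step 7**
Reactants: 9
Product: 10, the C10 epimer of 9 (trans-decalin, H-10 β)
Conditions: TMSOTf, Et3N, CH2Cl2, 0 °C → rt; then 1 M HCl, THF, 0 °C
Reagents that add atoms: none
Why: Soft enolisation gives the cross-conjugated C1(OTMS)=C10 dienol ether (C4 has no H) and caps O4, which avoids base-induced retro-aldol; kinetic protonation from the β face (α face blocked by C9-Me and C5-CO2Me) gives the trans ring fusion, and the transient C6/C7 enol ether and O4-TMS are hydrolysed in the same acid treatment.

**Step 8**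
Reactants: 10
Product: 11, trans-decalin tetraol: 1β-OH, 4α-OH, 6α-OH, 19-OH, 18-OTIPS, 9β-vinyl
Conditions: Li (excess), NH3(l)/THF, EtOH, −78 → −33 °C; NH4Cl
Reagents that add atoms: none
Why: Dissolving-metal reduction saturates C2=C3, reduces both ketones under thermodynamic control to the equatorial alcohols (1β, 6α; hydride reagents would give axial 1α-OH because of the syn-axial C19), and reduces the non-enolisable ester to C19H2OH (Bouveault–Blanc type), with ketyl formation at −78 °C expected to outpace retro-aldol of the C4 alkoxide; the terminal alkene and silyl ether survive.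

**Step 9**
Reactants: 11
Product: 12, 6α,19-O-isopropylidene acetal of 11 (1β-OH and 4α-OH free)
Conditions: Me2C(OMe)2, PPTS (cat.), CH2Cl2, rt
Reagents that add atoms: 2,2-dimethoxypropane, COC(C)(C)OC
Why: Acetonide formation: the primary 19-OH and adjacent secondary 6α-OH close the 1,3-dioxane, separating the 6,19 pair from the 1-OH; the tertiary 4-OH does not compete.

**Step 10**
Reactants: 12; 13, (S)-2-methylbutanoic anhydride
Product: 14, 1β-[(S)-2-methylbutanoyloxy] derivative of 12
Conditions: DMAP, Et3N, CH2Cl2, rt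
Reagents that add atoms: none (acyl group from 13)
Why: DMAP-catalysed acylation of the only free secondary alcohol; esterifying C1 before C12 is oxidised prevents 1,12-lactol formation in the next step.

**Step 11**
Reactants: 14
Product: 15, C12 aldehyde (9β-CH2CHO)
Conditions: PdCl2(PhCN)2, CuCl2, AgNO2 (cat.), t-BuOH/MeNO2, O2 (1 atm), rt
Reagents that add atoms: dioxygen, O=O
Why: Nitrite-modified aldehyde-selective Wacker oxidation; the quaternary allylic carbon reinforces anti-Markovnikov selectivity.

**Step 12**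
Reactants: 15; 16, 4-bromofuran-2(5H)-one
Product: 17, (12S)-12-hydroxy-13-en-15,16-olide (butenolide attached at C13)
Conditions: CrCl2, NiCl2 (cat.), Kishi chiral sulfonamide ligand, Et3N, THF/MeCN, rt
Reagents that add atoms: none (butenolide from 16)
Why: Nozaki–Hiyama–Kishi coupling: Ni inserts into the vinyl C–Br, transmetalation to Cr(III) and chemoselective aldehyde addition; the chiral ligand controls the C12 face (12S), since the ring stereocentres are remote.

**Step 13**
Reactants: 17; 13
Product: 18, 1β,12-bis[(S)-2-methylbutanoate]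
Conditions: DMAP, Et3N, CH2Cl2, 0 °C
Reagents that add atoms: none (acyl group from 13)
Why: Acylation of the secondary 12-OH with retention; done promptly to prevent translactonisation of the hydroxy-butenolide.

**Step 14**
Reactants: 18
Product: 19, 4α,18-diol (TIPS removed)
Conditions: TBAF, AcOH, THF, rt
Reagents that add atoms: none
Why: Buffered fluoride desilylation of the primary TIPS ether; buffering protects the butenolide and esters, and the acetonide is untouched.

**Step 15**
Reactants: 19
Product: 20, 4α,18-epoxide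
Conditions: PPh3, DIAD, THF, 0 °C → rt
Reagents that add atoms: none
Why: Intramolecular Mitsunobu etherification: the primary C18–O is activated and displaced by the tertiary C4 oxygen (3-exo-tet), so the C4 configuration is untouched.

**Step 16**
Reactants: 20
Product: 21, 18-chloro-4α,6α,19-triol 1β,12-diester
Conditions: HCl (4 M in dioxane), CH2Cl2, 0 °C; then MeOH added, 0 °C → rt
Reagents that add atoms: hydrogen chloride, Cl
Why: Chloride opens the protonated spiro-epoxide at the primary C18 (C4 is neopentyl and keeps its oxygen and configuration) before any methanol is present, and MeOH added afterwards removes the acetonide by acid-catalysed transketalisation.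

**Step 17**
Reactants: 21
Product: 22, ajugaciliatin A
Conditions: Ac2O, pyridine, DMAP (cat.), CH2Cl2, rt
Reagents that add atoms: acetic anhydride, CC(=O)OC(C)=O
Why: Acetylation of the primary 19-OH and secondary 6α-OH; the hindered tertiary 4-OH is not acylated.

## Compound list

1 | 5-(hydroxymethyl)furan-2-carbaldehyde (HMF) | O=Cc1ccc(CO)o1 | starting material
2 | methyl acetoacetate | CC(=O)CC(=O)OC | starting material
3 | methyl (2Z)-2-acetyl-3-[5-(hydroxymethyl)furan-2-yl]prop-2-enoate | CC(=O)/C(C(=O)OC)=C/c1ccc(CO)o1 | intermediate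
4 | methyl (2Z)-3-{5-[(TIPSO)methyl]furan-2-yl}-2-[1-(TIPSO)ethenyl]prop-2-enoate | C=C(O[Si](C(C)C)(C(C)C)C(C)C)/C(C(=O)OC)=C/c1ccc(CO[Si](C(C)C)(C(C)C)C(C)C)o1 | intermediate
5 | (E)-2-methylbut-2-enal (tiglic aldehyde) | C/C=C(\C)C=O | starting material
6 | Diels–Alder adduct (8α-Me, 9α-Me, 9β-CHO, 10β-furyl, C5=C6 silyl enol ether ester) | O=C[C@@]1(C)[C@H](C)CC(O[Si](C(C)C)(C(C)C)C(C)C)=C(C(=O)OC)[C@H]1c1ccc(CO[Si](C(C)C)(C(C)C)C(C)C)o1 | intermediate
7 | 9β-vinyl analogue of 6 | C=C[C@@]1(C)[C@H](C)CC(O[Si](C(C)C)(C(C)C)C(C)C)=C(C(=O)OC)[C@H]1c1ccc(CO[Si](C(C)C)(C(C)C)C(C)C)o1 | intermediate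
8 | Z-enedione from furan opening (C1/C4 diketone, 18-OTIPS) | C=C[C@@]1(C)[C@H](C)CC(O[Si](C(C)C)(C(C)C)C(C)C)=C(C(=O)OC)[C@H]1C(=O)/C=C\C(=O)CO[Si](C(C)C)(C(C)C)C(C)C | intermediate
9 | cis-decalin aldol (H-10α; Δ2-1-one, 4α-OH, 18-OTIPS, 5α-CO2Me, 6-one, 9β-vinyl) | C=C[C@@]1(C)[C@H](C)CC(=O)[C@]2(C(=O)OC)[C@H]1C(=O)C=C[C@]2(O)CO[Si](C(C)C)(C(C)C)C(C)C | intermediate
10 | trans-decalin (H-10β) epimer of 9 | C=C[C@@]1(C)[C@H](C)CC(=O)[C@]2(C(=O)OC)[C@@H]1C(=O)C=C[C@]2(O)CO[Si](C(C)C)(C(C)C)C(C)C | intermediate
11 | 1β,4α,6α,19-tetraol, 18-OTIPS, 9β-vinyl | C=C[C@@]1(C)[C@H](C)C[C@H](O)[C@]2(CO)[C@@H]1[C@H](O)CC[C@]2(O)CO[Si](C(C)C)(C(C)C)C(C)C | intermediate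
12 | 6α,19-acetonide of 11 | C=C[C@@]1(C)[C@H](C)C[C@H](OC(C)(C)OC3)[C@]23[C@@H]1[C@H](O)CC[C@]2(O)CO[Si](C(C)C)(C(C)C)C(C)C | intermediate
13 | (S)-2-methylbutanoic anhydride | CC[C@H](C)C(=O)OC(=O)[C@@H](C)CC | starting material
14 | 1β-[(S)-2-methylbutanoate] of 12 | C=C[C@@]1(C)[C@H](C)C[C@H](OC(C)(C)OC3)[C@]23[C@@H]1[C@H](OC(=O)[C@@H](C)CC)CC[C@]2(O)CO[Si](C(C)C)(C(C)C)C(C)C | intermediate
15 | C12 aldehyde (9β-CH2CHO) | O=CC[C@@]1(C)[C@H](C)C[C@H](OC(C)(C)OC3)[C@]23[C@@H]1[C@H](OC(=O)[C@@H](C)CC)CC[C@]2(O)CO[Si](C(C)C)(C(C)C)C(C)C | intermediate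
16 | 4-bromofuran-2(5H)-one | O=C1C=C(Br)CO1 | starting material
17 | (12S)-12-hydroxy butenolide | O[C@@H](C[C@@]1(C)[C@H](C)C[C@H](OC(C)(C)OC3)[C@]23[C@@H]1[C@H](OC(=O)[C@@H](C)CC)CC[C@]2(O)CO[Si](C(C)C)(C(C)C)C(C)C)C1=CC(=O)OC1 | intermediate
18 | 1β,12-bis[(S)-2-methylbutanoate], 18-OTIPS, 6,19-acetonide | CC[C@H](C)C(=O)O[C@@H](C[C@@]1(C)[C@H](C)C[C@H](OC(C)(C)OC3)[C@]23[C@@H]1[C@H](OC(=O)[C@@H](C)CC)CC[C@]2(O)CO[Si](C(C)C)(C(C)C)C(C)C)C1=CC(=O)OC1 | intermediate
19 | 4α,18-diol | CC[C@H](C)C(=O)O[C@@H](C[C@@]1(C)[C@H](C)C[C@H](OC(C)(C)OC3)[C@]23[C@@H]1[C@H](OC(=O)[C@@H](C)CC)CC[C@]2(O)CO)C1=CC(=O)OC1 | intermediate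
20 | 4α,18-epoxide | CC[C@H](C)C(=O)O[C@@H](C[C@@]1(C)[C@H](C)C[C@H](OC(C)(C)OC3)[C@]23[C@@H]1[C@H](OC(=O)[C@@H](C)CC)CC[C@]2(O4)C4)C1=CC(=O)OC1 | intermediate
21 | 18-chloro-4α,6α,19-triol 1β,12-diester | CC[C@H](C)C(=O)O[C@@H](C[C@@]1(C)[C@H](C)C[C@H](O)[C@]2(CO)[C@@H]1[C@H](OC(=O)[C@@H](C)CC)CC[C@]2(O)CCl)C1=CC(=O)OC1 | intermediate
22 | ajugaciliatin A: (12S)-6α,19-diacetoxy-18-chloro-4α-hydroxy-1β,12-bis[(S)-2-methylbutanoyloxy]-neo-clerod-13-en-15,16-olide | CC[C@H](C)C(=O)O[C@@H](C[C@@]1(C)[C@H](C)C[C@H](OC(C)=O)[C@]2(COC(C)=O)[C@@H]1[C@H](OC(=O)[C@@H](C)CC)CC[C@]2(O)CCl)C1=CC(=O)OC1 | target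

## Summary

Total steps: 17. Longest linear sequence: 17 (from HMF, 1; all other partners are purchased).

Steps most likely to fail, each with a fallback that changes the approach:

1. **Step 6 (Mukaiyama aldol onto the enedione from Step 5).** The C4 configuration, the low nucleophilicity of the ester-bearing TIPS enol ether and Z→E isomerisation of enedione 8 are the concerns. Fallback: start from furfural instead of HMF so the unmasked C4 is an aldehyde and the aldol gives a secondary carbinol; later oxidise C4 to the ketone and add LiCH2Cl axially (β face) to install C18 and the chlorohydrin on the rigid trans-decalin.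
2. **Step 3 (asymmetric Diels–Alder of the push–pull diene).** Reactivity, competing 1,2-Mukaiyama addition, endo ratio and ee are all untested for this diene. Fallback: make ring B from 2-(triisopropylsilyloxy)buta-1,3-diene and tiglic aldehyde, then Saegusa oxidation, α-iodination/Pd-carbonylation to the 2-carbomethoxy enone, and Lewis-acid Friedel–Crafts conjugate addition of 2-[(TIPSO)methyl]furan at C10 (anti to the axial C9-methyl, giving the same C10 configuration).
3. **Step 8 (global Li/NH3 reduction).** Retro-aldol of the C4 alkoxide, reductive coupling within the β-ketoester and incomplete stereocontrol at C1/C6 are possible. Fallback: reduce stepwise with hydride chemistry (Stryker CuH conjugate reduction of the enone, then LiBH4 for the ketones and ester, giving 6α-OH and the axial 1α-OH), form the 6,19-acetonide, and invert C1 by Mitsunobu esterification with (S)-2-methylbutanoic acid, which installs the 1β-ester directly.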